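## Retrosynthetic overview

1. Target 26 ⇐ propanoylation of the C8 alcohol, freed from silyl ether macrocycle 24.
2. Ten-membered carbocycle (formed last) ⇐ ring-closing metathesis at C2=C3 of diene 22, hydrogenated in the same pot.
3. Butenolide (formed second) ⇐ Nozaki–Hiyama–Kishi union of vinyl iodide 20 (fragment W: C1, C2, C7–C14) with epoxy aldehyde 7 (fragment E: C3–C6, C15), then lactonisation; sets C6.
4. Fragment W ⇐ copper–bis(oxazoline) Mukaiyama aldol (C10), zinc–ProPhenol alkynylation (C8), iodo-aldol with formaldehyde (C7=C11, C13).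
5. Fragment E ⇐ Sharpless epoxidation of a (Z)-dienol (epoxide formed first; C4, C5).

Assumption: the SMILES is read as (4R,5S,6S,8S,10R) in germacrane numbering (C1 ketone, C4/C5 epoxide, C6 lactone carbinol, C7=C11 butenolide alkene, C8 propanoate, C10 tertiary acetate, C12 lactone carbonyl, C13 acetoxymethyl); these locants are used throughout.
Assumption: the chiral catalysts of steps 8 and 10 induce in the sense stated; the mirror-image ligand is used if the opposite sense is found.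

## Route

Step 1
Reactants: 1 but-3-en-2-one; 2 ethynylmagnesium bromide
Product: 3 3-methylpent-1-en-4-yn-3-ol (racemic)
Conditions: THF, 0 °C; aq. NH4Cl
Reagents that add atoms: none
Why: 1,2-Grignard addition of the alkynyl nucleophile to the enone carbonyl; the stereocentre is lost in step 2.

Step 2
Reactants: 3 3-methylpent-1-en-4-yn-3-ol
Product: 4 (2Z)-3-methylpent-2-en-4-yn-1-ol
Conditions: dilute H2SO4, 50 °C; fractional distillation from the minor E isomer
Reagents that add atoms: water, O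
Why: acid-catalysed 1,3-allylic transposition of the tertiary carbinol to the conjugated primary enynol, Z isomer predominant.

Step 3
Reactants: 4 (2Z)-3-methylpent-2-en-4-yn-1-ol
Product: 5 (2Z)-3-methylpenta-2,4-dien-1-ol
Conditions: H2 (1 atm), Pd/CaCO3–Pb(OAc)2, quinoline, Et2O/pentane, 0 °C
Reagents that add atoms: none
Why: Lindlar semi-hydrogenation of the terminal alkyne stops at the vinyl group and leaves the Z-trisubstituted alkene untouched.

Step 4
Reactants: 5 (2Z)-3-methylpenta-2,4-dien-1-ol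
Product: 6 [(2S,3R)-3-ethenyl-3-methyloxiran-2-yl]methanol
Conditions: Ti(OiPr)4 (10 mol%), L-(+)-diethyl tartrate (12 mol%), t-BuOOH, 4 Å sieves, CH2Cl2, −20 °C
Reagents that add atoms: tert-butyl hydroperoxide, CC(C)(C)OO
Why: Sharpless asymmetric epoxidation oxidises only the allylic-alcohol alkene; the L-tartrate delivers oxygen to the face that gives C4 R and C5 S (cis epoxide from the Z alkene).

Step 5
Reactants: 6 [(2S,3R)-3-ethenyl-3-methyloxiran-2-yl]methanol
Product: 7 (2R,3R)-3-ethenyl-3-methyloxirane-2-carbaldehyde (fragment E)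
Conditions: TEMPO (10 mol%), PhI(OAc)2, CH2Cl2, rt; used as a solution
Reagents that add atoms: none
Why: oxoammonium (TEMPO) oxidation of the primary alcohol under neutral conditions; the epoxide carbons are unchanged (the descriptor changes only through CIP priorities).

Step 6
Reactants: 8 5-chloropentan-2-one
Product: 9 5-chloropentane-2,3-dione
Conditions: SeO2, 1,4-dioxane/H2O, 90 °C
Reagents that add atoms: selenium dioxide, O=[Se]=O
Why: Riley oxidation of the α-methylene (preferred over the α-methyl) gives the 1,2-diketone carrying a β-chloroethyl group as a masked vinyl ketone.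

Step 7
Reactants: 10 S-ethyl ethanethioate
Product: 11 [1-(ethylsulfanyl)ethenyl]oxy(trimethyl)silane
Conditions: LiN(iPr)2, THF, −78 °C; Me3SiCl
Reagents that add atoms: chlorotrimethylsilane, C[Si](C)(C)Cl
Why: kinetic enolisation and O-silylation give the silyl ketene thioacetal needed for the Mukaiyama aldol.

Step 8
Reactants: 9 5-chloropentane-2,3-dione; 11 [1-(ethylsulfanyl)ethenyl]oxy(trimethyl)silane
Product: 12 S-ethyl (3R)-6-chloro-3-methyl-4-oxo-3-[(trimethylsilyl)oxy]hexanethioate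
Conditions: Cu(OTf)2 (10 mol%), (R,R)-2,2′-(propane-2,2-diyl)bis(4-tert-butyl-4,5-dihydrooxazole) (11 mol%), THF, −78 °C; non-acidic work-up
Reagents that add atoms: none
Why: Evans-type catalytic Mukaiyama aldol on the copper-chelated diketone; attack at the less hindered methyl-ketone carbonyl on the face left open by the ligand sets C10 as R, with silyl transfer to the new tertiary oxygen.

Step 9
Reactants: 12 S-ethyl (3R)-6-chloro-3-methyl-4-oxo-3-[(trimethylsilyl)oxy]hexanethioate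
Product: 13 (3R)-6-chloro-3-methyl-4-oxo-3-[(trimethylsilyl)oxy]hexanal
Conditions: Et3SiH, Pd/C (10%), acetone, rt
Reagents that add atoms: none
Why: Fukuyama reduction converts the thioester to the aldehyde without touching the ketone, alkyl chloride or silyl ether.

Step 10
Reactants: 13 (3R)-6-chloro-3-methyl-4-oxo-3-[(trimethylsilyl)oxy]hexanal; 14 methyl prop-2-ynoate
Product: 15 methyl (4S,6R)-9-chloro-4-hydroxy-6-methyl-7-oxo-6-[(trimethylsilyl)oxy]non-2-ynoate
Conditions: Me2Zn, (R,R)-ProPhenol (20 mol%), Ph3PO (40 mol%), toluene, 4 °C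
Reagents that add atoms: none
Why: catalytic asymmetric alkynylation by the dinuclear zinc–ProPhenol complex adds the propiolate to the aldehyde only (not the hindered ketone) and sets C8 as S by reagent control.

Step 11
Reactants: 15 methyl (4S,6R)-9-chloro-4-hydroxy-6-methyl-7-oxo-6-[(trimethylsilyl)oxy]non-2-ynoate
Product: 16 methyl (4S,6R)-4-[(tert-butyldimethylsilyl)oxy]-9-chloro-6-methyl-7-oxo-6-[(trimethylsilyl)oxy]non-2-ynoate
Conditions: TBSOTf, 2,6-lutidine, CH2Cl2, −78 °C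
Reagents that add atoms: tert-butyldimethylsilyl trifluoromethanesulfonate, CC(C)(C)[Si](C)(C)OS(=O)(=O)C(F)(F)F
Why: silyl protection of the C8 alcohol prevents its lactonisation in step 12 and β-elimination from the alkenylchromium in step 14.

Step 12
Reactants: 16 methyl (4S,6R)-4-[(tert-butyldimethylsilyl)oxy]-9-chloro-6-methyl-7-oxo-6-[(trimethylsilyl)oxy]non-2-ynoate
Product: 18 methyl (2Z,4S,6R)-4-[(tert-butyldimethylsilyl)oxy]-9-chloro-6-hydroxy-2-(hydroxymethyl)-3-iodo-6-methyl-7-oxonon-2-enoate, via trimethylsilyl ether adduct 17 (not isolated)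
Conditions: MgI2, monomeric CH2O, CH2Cl2, −78 → 0 °C; then 1 M HCl/THF, 0 °C
Reagents that add atoms: magnesium iodide, [Mg+2].[I-].[I-]; formaldehyde, C=O
Why: iodo-aldol (β-iodo Morita–Baylis–Hillman) reaction: iodide adds to the ynoate and the magnesium β-iodoallenoate traps formaldehyde at the α-carbon, iodine ending syn to the ester with the branched C8 side anti; the acidic work-up frees the tertiary alcohol.

Step 13
Reactants: 18 methyl (2Z,4S,6R)-4-[(tert-butyldimethylsilyl)oxy]-9-chloro-6-hydroxy-2-(hydroxymethyl)-3-iodo-6-methyl-7-oxonon-2-enoate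
Product: 20 methyl (2Z,4S,6R)-6-(acetyloxy)-2-[(acetyloxy)methyl]-4-[(tert-butyldimethylsilyl)oxy]-3-iodo-6-methyl-7-oxonona-2,8-dienoate (fragment W), via diacetate chloro ketone 19 (not isolated)
Conditions: Ac2O, Sc(OTf)3 (2 mol%), MeCN, −20 °C; then Et3N, 0 °C
Reagents that add atoms: acetic anhydride, CC(=O)OC(C)=O
Why: Lewis-acid-catalysed acetylation esterifies the primary and the tertiary α-ketol hydroxyls, then E1cB loss of HCl from the β-chloro ketone unveils the vinyl ketone.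

Step 14
Reactants: 20 fragment W (vinyl iodide); 7 fragment E (epoxy aldehyde, 3 equiv)
Product: 22 (1S,3R)-1-{(2S)-4-[(acetyloxy)methyl]-2-[(2S,3R)-3-ethenyl-3-methyloxiran-2-yl]-5-oxo-2,5-dihydrofuran-3-yl}-1-[(tert-butyldimethylsilyl)oxy]-3-methyl-4-oxohex-5-en-3-yl acetate, via open hydroxy ester 21 (not isolated)
Conditions: CrCl2 (8 equiv), NiCl2 (2 mol%), DMF, rt; aq. NH4Cl
Reagents that add atoms: none
Why: Nozaki–Hiyama–Kishi coupling: the alkenylchromium (olefin geometry retained) adds to the aldehyde under Felkin–Anh control, anti to the epoxide C–O, setting C6 as S, and the alkoxide closes the butenolide on the cis ester.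

Step 15
Reactants: 22 butenolide diene
Product: 24 (4R,5S,6S,8S,10R)-10,13-diacetoxy-8-[(tert-butyldimethylsilyl)oxy]-4,5-epoxy-1-oxogermacr-7(11)-en-12,6-olide, via unsaturated macrocycle 23 (not isolated)
Conditions: second-generation Hoveyda–Grubbs catalyst (15 mol%), toluene (0.5 mM), 80 °C; then H2 (5 atm), 40 °C
Reagents that add atoms: none
Why: ring-closing metathesis of the vinyl ketone with the vinyl epoxide closes the ten-membered ring with loss of ethene; under H2 the spent ruthenium carbene becomes a hydride that saturates only the new disubstituted C2=C3 bond, leaving the tetrasubstituted butenolide alkene and all stereocentres untouched.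

Step 16
Reactants: 24 silyl ether macrocycle
Product: 25 (4R,5S,6S,8S,10R)-10,13-diacetoxy-4,5-epoxy-8-hydroxy-1-oxogermacr-7(11)-en-12,6-olide
Conditions: HF·pyridine, excess pyridine, THF, 0 °C → rt
Reagents that add atoms: none
Why: buffered fluoride desilylation frees the C8 alcohol without base (no γ-deprotonation of the butenolide) and without opening the epoxide.

Step 17
Reactants: 25 C8 alcohol
Product: 26 (4R,5S,6S,8S,10R)-10,13-diacetoxy-4,5-epoxy-1-oxo-8-(propanoyloxy)germacr-7(11)-en-12,6-olide (target)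
Conditions: (EtCO)2O, pyridine, DMAP (cat.), CH2Cl2, 0 °C
Reagents that add atoms: propanoic anhydride, CCC(=O)OC(=O)CC
Why: DMAP-catalysed acylation of the only free hydroxyl with retention at C8 gives the target.

## Compound list

1 | but-3-en-2-one | CC(=O)C=C | starting material
2 | ethynylmagnesium bromide | C#C[Mg]Br | starting material
3 | 3-methylpent-1-en-4-yn-3-ol (racemic) | C=CC(C)(O)C#C | intermediate
4 | (2Z)-3-methylpent-2-en-4-yn-1-ol | OC/C=C(/C)C#C | intermediate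
5 | (2Z)-3-methylpenta-2,4-dien-1-ol | OC/C=C(/C)C=C | intermediate
6 | [(2S,3R)-3-ethenyl-3-methyloxiran-2-yl]methanol | C=C[C@@]1(C)O[C@H]1CO | intermediate
7 | (2R,3R)-3-ethenyl-3-methyloxirane-2-carbaldehyde (fragment E) | C=C[C@@]1(C)O[C@H]1C=O | intermediate
8 | 5-chloropentan-2-one | CC(=O)CCCCl | starting material
9 | 5-chloropentane-2,3-dione | CC(=O)C(=O)CCCl | intermediate
10 | S-ethyl ethanethioate | CCSC(C)=O | starting material
11 | [1-(ethylsulfanyl)ethenyl]oxy(trimethyl)silane | C=C(SCC)O[Si](C)(C)C | intermediate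
12 | S-ethyl (3R)-6-chloro-3-methyl-4-oxo-3-[(trimethylsilyl)oxy]hexanethioate | CCSC(=O)C[C@@](C)(O[Si](C)(C)C)C(=O)CCCl | intermediate
13 | (3R)-6-chloro-3-methyl-4-oxo-3-[(trimethylsilyl)oxy]hexanal | O=CC[C@@](C)(O[Si](C)(C)C)C(=O)CCCl | intermediate
14 | methyl prop-2-ynoate | COC(=O)C#C | starting material
15 | methyl (4S,6R)-9-chloro-4-hydroxy-6-methyl-7-oxo-6-[(trimethylsilyl)oxy]non-2-ynoate | COC(=O)C#C[C@@H](O)C[C@@](C)(O[Si](C)(C)C)C(=O)CCCl | intermediate
16 | methyl (4S,6R)-4-[(tert-butyldimethylsilyl)oxy]-9-chloro-6-methyl-7-oxo-6-[(trimethylsilyl)oxy]non-2-ynoate | COC(=O)C#C[C@@H](O[Si](C)(C)C(C)(C)C)C[C@@](C)(O[Si](C)(C)C)C(=O)CCCl | intermediate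
17 | methyl (2Z,4S,6R)-4-[(tert-butyldimethylsilyl)oxy]-9-chloro-2-(hydroxymethyl)-3-iodo-6-methyl-7-oxo-6-[(trimethylsilyl)oxy]non-2-enoate | COC(=O)/C(CO)=C(\I)[C@@H](O[Si](C)(C)C(C)(C)C)C[C@@](C)(O[Si](C)(C)C)C(=O)CCCl | intermediate
18 | methyl (2Z,4S,6R)-4-[(tert-butyldimethylsilyl)oxy]-9-chloro-6-hydroxy-2-(hydroxymethyl)-3-iodo-6-methyl-7-oxonon-2-enoate | COC(=O)/C(CO)=C(\I)[C@@H](O[Si](C)(C)C(C)(C)C)C[C@@](C)(O)C(=O)CCCl | intermediate
19 | methyl (2Z,4S,6R)-6-(acetyloxy)-2-[(acetyloxy)methyl]-4-[(tert-butyldimethylsilyl)oxy]-9-chloro-3-iodo-6-methyl-7-oxonon-2-enoate | COC(=O)/C(COC(C)=O)=C(\I)[C@@H](O[Si](C)(C)C(C)(C)C)C[C@@](C)(OC(C)=O)C(=O)CCCl | intermediate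
20 | methyl (2Z,4S,6R)-6-(acetyloxy)-2-[(acetyloxy)methyl]-4-[(tert-butyldimethylsilyl)oxy]-3-iodo-6-methyl-7-oxonona-2,8-dienoate (fragment W) | COC(=O)/C(COC(C)=O)=C(\I)[C@@H](O[Si](C)(C)C(C)(C)C)C[C@@](C)(OC(C)=O)C(=O)C=C | intermediate
21 | methyl (2E,4S,6R)-6-(acetyloxy)-2-[(acetyloxy)methyl]-4-[(tert-butyldimethylsilyl)oxy]-3-{(S)-[(2S,3R)-3-ethenyl-3-methyloxiran-2-yl](hydroxy)methyl}-6-methyl-7-oxonona-2,8-dienoate (as its chromium alkoxide) | COC(=O)/C(COC(C)=O)=C(\[C@H](O)[C@@H]1O[C@]1(C)C=C)[C@@H](O[Si](C)(C)C(C)(C)C)C[C@@](C)(OC(C)=O)C(=O)C=C | intermediate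
22 | (1S,3R)-1-{(2S)-4-[(acetyloxy)methyl]-2-[(2S,3R)-3-ethenyl-3-methyloxiran-2-yl]-5-oxo-2,5-dihydrofuran-3-yl}-1-[(tert-butyldimethylsilyl)oxy]-3-methyl-4-oxohex-5-en-3-yl acetate | CC(C)(C)[Si](C)(C)O[C@@H](C[C@@](C)(OC(C)=O)C(=O)C=C)C1=C(COC(C)=O)C(=O)O[C@@H]1[C@@H]1O[C@]1(C)C=C | intermediate
23 | (4R,5S,6S,8S,10R)-10,13-diacetoxy-8-[(tert-butyldimethylsilyl)oxy]-4,5-epoxy-1-oxogermacra-2,7(11)-dien-12,6-olide (C2=C3 geometry not controlled) | CC(C)(C)[Si](C)(C)O[C@H]1C[C@@](C)(OC(C)=O)C(=O)C=C[C@@]2(C)O[C@H]2[C@H]2OC(=O)C(COC(C)=O)=C12 | intermediate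
24 | (4R,5S,6S,8S,10R)-10,13-diacetoxy-8-[(tert-butyldimethylsilyl)oxy]-4,5-epoxy-1-oxogermacr-7(11)-en-12,6-olide | CC(C)(C)[Si](C)(C)O[C@H]1C[C@@](C)(OC(C)=O)C(=O)CC[C@@]2(C)O[C@H]2[C@H]2OC(=O)C(COC(C)=O)=C12 | intermediate
25 | (4R,5S,6S,8S,10R)-10,13-diacetoxy-4,5-epoxy-8-hydroxy-1-oxogermacr-7(11)-en-12,6-olide | O[C@H]1C[C@@](C)(OC(C)=O)C(=O)CC[C@@]2(C)O[C@H]2[C@H]2OC(=O)C(COC(C)=O)=C12 | intermediate
26 | (4R,5S,6S,8S,10R)-10,13-diacetoxy-4,5-epoxy-1-oxo-8-(propanoyloxy)germacr-7(11)-en-12,6-olide | CCC(=O)O[C@H]1C[C@@](C)(OC(C)=O)C(=O)CC[C@@]2(C)O[C@H]2[C@H]2OC(=O)C(COC(C)=O)=C12 | target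

## Step count and risks

Total step count: 17 (fragment E: steps 1–5; fragment W: steps 6–13; union and endgame: steps 14–17).
Longest linear sequence: 11 steps (6, 8, 9, 10, 11, 12, 13, 14, 15, 16, 17).

Steps most likely to fail:

Step 12 (iodo-aldol on a β-branched ynoate; rate and alkene geometry are uncertain). The fallback sets out from 16 and comes back at 22. Gold-catalysed hydration of the ynoate (Ph3PAuNTf2, wet dioxane; the tertiary trimethylsilyl ether is lost) gives the β-keto ester F1. C-alkylation with bromomethyl acetate (K2CO3, acetone) gives the α-(acetoxymethyl) keto ester F2. Triflation of the chelated potassium enolate (KN(SiMe3)2, PhNTf2, −78 °C) gives the (Z)-enol triflate F3, whose geometry is fixed by chelation and not by the size of the C8 branch. Acetylation and dehydrochlorination as in step 13 give the vinyl ketone triflate F4, which is coupled with 7 under the CrCl2/NiCl2 conditions of step 14 to reach 22.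

Step 14 (intermolecular coupling of a tetrasubstituted alkenyl iodide). The fallback sets out from 20 and 7 and comes back at 24. The order of the two unions is reversed: cross-metathesis of the vinyl ketone of 20 with excess 7 (second-generation Hoveyda–Grubbs catalyst) gives the enone aldehyde F5. Diimide reduction of the disubstituted enone alkene (2-nitrobenzenesulfonohydrazide, Et3N) gives the saturated iodo aldehyde F6. The hindered alkenyl iodide then adds intramolecularly to the aldehyde (CrCl2, NiCl2, DMF, high dilution), closing the ten-membered ring and the butenolide in one operation.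

Step 15 (ring-closing metathesis to a ten-membered enone). The fallback sets out from 22 and comes back at 24. The electron-poor, sp2-flanked olefin is exchanged for an allylic alcohol before ring closure: Luche reduction (NaBH4, CeCl3·7H2O, MeOH, −78 °C) gives the allylic alcohol F7 as C1 epimers. Ring-closing metathesis of this more flexible and more reactive diene gives the cyclic allylic alcohol F8. Diimide reduction gives the saturated alcohol F9, and Dess–Martin oxidation of C1 gives 24.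

## Further compounds

F1 | step 12 | methyl (4S,6R)-4-[(tert-butyldimethylsilyl)oxy]-9-chloro-6-hydroxy-6-methyl-3,7-dioxononanoate | COC(=O)CC(=O)[C@@H](O[Si](C)(C)C(C)(C)C)C[C@@](C)(O)C(=O)CCCl
F2 | step 12 | methyl (4S,6R)-2-[(acetyloxy)methyl]-4-[(tert-butyldimethylsilyl)oxy]-9-chloro-6-hydroxy-6-methyl-3,7-dioxononanoate (C2 epimers) | COC(=O)C(COC(C)=O)C(=O)[C@@H](O[Si](C)(C)C(C)(C)C)C[C@@](C)(O)C(=O)CCCl
F3 | step 12 | methyl (2Z,4S,6R)-2-[(acetyloxy)methyl]-4-[(tert-butyldimethylsilyl)oxy]-9-chloro-6-hydroxy-6-methyl-7-oxo-3-{[(trifluoromethyl)sulfonyl]oxy}non-2-enoate | COC(=O)/C(COC(C)=O)=C(\OS(=O)(=O)C(F)(F)F)[C@@H](O[Si](C)(C)C(C)(C)C)C[C@@](C)(O)C(=O)CCCl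
F4 | step 12 | methyl (2Z,4S,6R)-6-(acetyloxy)-2-[(acetyloxy)methyl]-4-[(tert-butyldimethylsilyl)oxy]-6-methyl-7-oxo-3-{[(trifluoromethyl)sulfonyl]oxy}nona-2,8-dienoate | COC(=O)/C(COC(C)=O)=C(\OS(=O)(=O)C(F)(F)F)[C@@H](O[Si](C)(C)C(C)(C)C)C[C@@](C)(OC(C)=O)C(=O)C=C
F5 | step 14 | methyl (2Z,4S,6R,8E)-6-(acetyloxy)-2-[(acetyloxy)methyl]-4-[(tert-butyldimethylsilyl)oxy]-9-[(2R,3R)-3-formyl-2-methyloxiran-2-yl]-3-iodo-6-methyl-7-oxonona-2,8-dienoate | COC(=O)/C(COC(C)=O)=C(\I)[C@@H](O[Si](C)(C)C(C)(C)C)C[C@@](C)(OC(C)=O)C(=O)/C=C/[C@@]1(C)O[C@H]1C=O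
F6 | step 14 | methyl (2Z,4S,6R)-6-(acetyloxy)-2-[(acetyloxy)methyl]-4-[(tert-butyldimethylsilyl)oxy]-9-[(2R,3R)-3-formyl-2-methyloxiran-2-yl]-3-iodo-6-methyl-7-oxonon-2-enoate | COC(=O)/C(COC(C)=O)=C(\I)[C@@H](O[Si](C)(C)C(C)(C)C)C[C@@](C)(OC(C)=O)C(=O)CC[C@@]1(C)O[C@H]1C=O
F7 | step 15 | (1S,3R)-1-{(2S)-4-[(acetyloxy)methyl]-2-[(2S,3R)-3-ethenyl-3-methyloxiran-2-yl]-5-oxo-2,5-dihydrofuran-3-yl}-1-[(tert-butyldimethylsilyl)oxy]-4-hydroxy-3-methylhex-5-en-3-yl acetate (C4 epimers of the chain) | CC(C)(C)[Si](C)(C)O[C@@H](C[C@@](C)(OC(C)=O)C(O)C=C)C1=C(COC(C)=O)C(=O)O[C@@H]1[C@@H]1O[C@]1(C)C=C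
F8 | step 15 | (4R,5S,6S,8S,10R)-10,13-diacetoxy-8-[(tert-butyldimethylsilyl)oxy]-4,5-epoxy-1-hydroxygermacra-2,7(11)-dien-12,6-olide (C1 epimers) | CC(C)(C)[Si](C)(C)O[C@H]1C[C@@](C)(OC(C)=O)C(O)C=C[C@@]2(C)O[C@H]2[C@H]2OC(=O)C(COC(C)=O)=C12
F9 | step 15 | (4R,5S,6S,8S,10R)-10,13-diacetoxy-8-[(tert-butyldimethylsilyl)oxy]-4,5-epoxy-1-hydroxygermacr-7(11)-en-12,6-olide (C1 epimers) | CC(C)(C)[Si](C)(C)O[C@H]1C[C@@](C)(OC(C)=O)C(O)CC[C@@]2(C)O[C@H]2[C@H]2OC(=O)C(COC(C)=O)=C12
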